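**Plan**

1. The target is ring A (C5a, C6-OH, C7-acyl, C8-OH, C9-H, C9a) fused to a 2,5-dihydrooxepine (O1, C2H2, C3(CH3)=C4H, C5H2); it has no stereocentre.
2. Enabling feature: the enol-ether bond C5a=C9a of the oxepine lies inside ring A and is skipped from C3=C4 through C5. This is the product pattern of a [3,3] retro-Claisen shift of a 2-vinylcyclopropyl ketone, provided ring A is still a cyclohexane-1,3-dione.
3. Retrosynthetic cuts, in order: C7–C(=O) (aryllithium plus Weinreb amide); C8–O (C–H borylation/oxidation); ring A dehydrogenation; O1–C2 (retro-Claisen, which restores the C4–C5a cyclopropane bond); then C5–C5a and C4–C5a of the cyclopropane (dione plus isoprene dibromide).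
4. Forward order: cyclopropane (steps 1–2), oxepine by ring expansion (step 3), ring A aromatised (steps 4–5), C8 oxygen (steps 6–8), side chain joined at C7 (steps 9–11), deprotection (step 12).
5. Stereochemistry: the transient stereocentres (cyclopropane CH of 5, C7 of 8) are racemic and are erased; the cis C3=C4 geometry is imposed by the ring-forming sigmatropic shift.

Key step: step 3

Assumption (chemistry): in step 2 the first C-alkylation is taken to occur at the CH2Br remote from the methyl group, and spirodione 5 is taken to survive a cold, halide-free work-up; any 6 already present at that stage is simply carried into step 3.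

**Route**

Step 1
Reactants: 1 isoprene (2-methylbuta-1,3-diene)
Product: 2 (2E)-1,4-dibromo-2-methylbut-2-ene
Conditions: Br2 (1.0 equiv), CH2Cl2, −20 °C; then rt; distillation
Reagents that add atoms: bromine, BrBr
Why: Electrophilic addition of bromine to a conjugated diene proceeds through an allylic cation whose 1,4-capture, followed by equilibration of the kinetic 1,2-adducts, should leave the thermodynamically preferred (E)-1,4-dibromide.

Step 2
Reactants: 3 cyclohexane-1,3-dione; 2 (2E)-1,4-dibromo-2-methylbut-2-ene
Product: 5 1-(prop-1-en-2-yl)spiro[2.5]octane-4,8-dione (racemic), via bromoallyl dione 4 (not isolated)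
Conditions: Cs2CO3 (2.2 equiv), DMF, 0 °C; cold aqueous work-up (removes bromide), concentration below 20 °C
Reagents that add atoms: none
Why: Double alkylation of a cyclic β-diketone: the soft cesium diketonate should be C-alkylated (SN2) at the CH2Br remote from the methyl group, and the enolate of 4 should then close the three-membered ring by intramolecular 3-exo SN2' displacement of the second bromide, a known way from 1,3-diones and 1,4-dibromobut-2-enes to 2-vinylcyclopropane-1,1-diketones; the cyclopropane stereocentre forms as a racemate because nothing in the system is chiral.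

Step 3
Reactants: 5 1-(prop-1-en-2-yl)spiro[2.5]octane-4,8-dione
Product: 6 3-methyl-2,5,8,9-tetrahydro-1-benzoxepin-6(7H)-one
Conditions: toluene (acid- and halide-free), 60 °C, Ar
Reagents that add atoms: none
Why: Thermal retro-Claisen ([3,3]-sigmatropic) rearrangement of a 2-vinylcyclopropyl ketone: in a boat-shaped six-atom array (carbonyl O, carbonyl C, spiro C, cyclopropane CH, isopropenyl C, terminal CH2) the oxygen bonds to the terminal CH2 while the spiro C–CH cyclopropane bond breaks, so that O1–C2, the C3=C4 alkene and the C5a=C9a enol ether arise in one concerted six-electron event. The closest known reaction type is the rearrangement of cis-2-vinylcyclopropanecarbaldehydes and of 2-vinylcyclopropane-1,1-diketones to 2,5-dihydrooxepines. The seven-membered ring is closed by ring expansion of the cyclopropane (three ring atoms plus the four-atom O=C/C=C bridge) and not by an end-to-end cyclisation, so no exo/endo closure mode applies. No stereocentre is created, the single one of 5 is consumed, and the C3=C4 bond can only be cis because it is born inside the ring. The step needs periselectivity for the [3,3] shift over ionic ring opening and re-closure to the 2-isopropenyl-2,3-dihydrofuran (Cloke–Wilson pathway); the spiro centre keeps one of the two equivalent carbonyl groups permanently cis to the isopropenyl group (hence also a single constitution), and a neutral medium free of halide and acid at moderate temperature withholds the promoters of the ionic path. Loss of ring strain together with the gain of a vinylogous ester should place the equilibrium on the oxepine side.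

Step 4
Reactants: 6 3-methyl-2,5,8,9-tetrahydro-1-benzoxepin-6(7H)-one
Product: 8 3-methyl-7-(phenylselanyl)-2,5,8,9-tetrahydro-1-benzoxepin-6(7H)-one (racemic), via lithium enolate 7 (not isolated)
Conditions: LiN(i-Pr)2 (1.1 equiv), THF, −78 °C; PhSeCl (1.15 equiv), −78 °C; aq NH4Cl
Reagents that add atoms: benzeneselenenyl chloride, Cl[Se]c1ccccc1
Why: Kinetic deprotonation of a vinylogous ester takes place at the α' carbon (C7), as in Stork–Danheiser alkylations, and the cross-conjugated enolate 7 is trapped by PhSeCl (α-selenenylation of a ketone enolate) much faster than the ring alkene can react; the new C7 stereocentre is racemic and is erased in step 5.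

Step 5
Reactants: 8 3-methyl-7-(phenylselanyl)-2,5,8,9-tetrahydro-1-benzoxepin-6(7H)-one
Product: 11 3-methyl-2,5-dihydro-1-benzoxepin-6-ol, via selenoxide 9 (not isolated), via dienone 10 (not isolated)
Conditions: 30% aq H2O2 (2.5 equiv), pyridine (2 equiv), CH2Cl2, 0 °C to rt
Reagents that add atoms: none
Why: Selenoxide syn-elimination: oxidation at selenium gives selenoxide 9, which should eliminate at or below room temperature towards C8 to the cross-conjugated dienone 10, the keto tautomer of a phenol that enolises at once under pyridine buffering to aromatic ring A, while a small excess of buffered peroxide at 0 °C spares the isolated C3=C4 double bond.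

Step 6
Reactants: 11 3-methyl-2,5-dihydro-1-benzoxepin-6-ol
Product: 12 6-(methoxymethoxy)-3-methyl-2,5-dihydro-1-benzoxepine
Conditions: NaH (1.3 equiv), MOMCl (1.2 equiv), THF/DMF, 0 °C to rt
Reagents that add atoms: chloromethyl methyl ether (MOMCl), COCCl
Why: Williamson-type O-alkylation of the sodium phenoxide with an α-chloro ether installs the MOM acetal, which is inert to the borylation and later directs the lithiation.

Step 7
Reactants: 12 6-(methoxymethoxy)-3-methyl-2,5-dihydro-1-benzoxepine
Product: 14 6-(methoxymethoxy)-3-methyl-2,5-dihydro-1-benzoxepin-8-ol, via arylboronate 13 (not isolated)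
Conditions: [Ir(OMe)(cod)]2 (1.5 mol%), 4,4'-di-tert-butyl-2,2'-bipyridine (3 mol%), B2pin2 (0.7 equiv), THF, 70 °C; then 3 M aq NaOH, 30% aq H2O2, 0 °C to rt
Reagents that add atoms: hydrogen peroxide, OO
Why: Iridium-catalysed aromatic C–H borylation (Ishiyama–Miyaura–Hartwig) is sterically governed and should take place at C8, the only ring C–H without an ortho substituent (C7 is flanked by OMOM, C9 by O1), and alkaline peroxide oxidation of the C–B bond then gives the phenol at the same position while leaving the isolated alkene untouched.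

Step 8
Reactants: 14 6-(methoxymethoxy)-3-methyl-2,5-dihydro-1-benzoxepin-8-ol
Product: 15 6,8-bis(methoxymethoxy)-3-methyl-2,5-dihydro-1-benzoxepine
Conditions: NaH (1.3 equiv), MOMCl (1.2 equiv), THF/DMF, 0 °C to rt
Reagents that add atoms: chloromethyl methyl ether (MOMCl), COCCl
Why: The same Williamson-type MOM protection as in step 6 gives C7 two flanking acetal directing groups.

Step 9
Reactants: 16 3-(3,4-dihydroxyphenyl)propanoic acid
Product: 18 3-(3,4-dihydroxyphenyl)-N-methoxy-N-methylpropanamide, via benzotriazolyl ester 17 (not isolated)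
Conditions: MeNH(OMe)·HCl (1.3 equiv), EDC·HCl (1.2 equiv), HOBt (1.2 equiv), N-methylmorpholine (2.6 equiv), DMF, 0 °C to rt
Reagents that add atoms: N,O-dimethylhydroxylamine hydrochloride, CNOC.Cl
Why: Carbodiimide/HOBt amide coupling: the benzotriazolyl ester 17 should be captured by the nitrogen nucleophile far faster than by the catechol hydroxyls, so the Weinreb amide forms without phenol protection.

Step 10
Reactants: 18 3-(3,4-dihydroxyphenyl)-N-methoxy-N-methylpropanamide
Product: 19 3-[3,4-bis(methoxymethoxy)phenyl]-N-methoxy-N-methylpropanamide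
Conditions: MOMCl (3 equiv), i-Pr2NEt (4 equiv), CH2Cl2, 0 °C to rt
Reagents that add atoms: chloromethyl methyl ether (MOMCl), COCCl
Why: MOM protection of both catechol hydroxyls by alkylation with the α-chloro ether under amine base removes the acidic protons ahead of the organolithium step and leaves the Weinreb amide untouched.

Step 11
Reactants: 15 6,8-bis(methoxymethoxy)-3-methyl-2,5-dihydro-1-benzoxepine; 19 3-[3,4-bis(methoxymethoxy)phenyl]-N-methoxy-N-methylpropanamide
Product: 22 1-[6,8-bis(methoxymethoxy)-3-methyl-2,5-dihydro-1-benzoxepin-7-yl]-3-[3,4-bis(methoxymethoxy)phenyl]propan-1-one, via aryllithium 20 (not isolated), via lithium hemiaminal chelate 21 (not isolated)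
Conditions: 15 (1.2 equiv), n-BuLi (1.2 equiv), THF, 0 °C, 1 h; then 19 (1.0 equiv), −78 to 0 °C; sat. aq NH4Cl
Reagents that add atoms: none
Why: Directed ortho metalation followed by Weinreb ketone synthesis: n-BuLi should remove the C7 proton, which is acidified and pre-coordinated by two flanking OMOM groups (C9 has only one, plus the weaker ring ether), and aryllithium 20 adds to the amide to give the chelated tetrahedral lithium adduct 21, which cannot collapse before the quench and therefore delivers the ketone without over-addition.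

Step 12
Reactants: 22 1-[6,8-bis(methoxymethoxy)-3-methyl-2,5-dihydro-1-benzoxepin-7-yl]-3-[3,4-bis(methoxymethoxy)phenyl]propan-1-one
Product: 23 1-(6,8-dihydroxy-3-methyl-2,5-dihydro-1-benzoxepin-7-yl)-3-(3,4-dihydroxyphenyl)propan-1-one (CNP0203471.0)
Conditions: 1.25 M HCl in MeOH, 40 °C, Ar
Reagents that add atoms: none
Why: Acid-catalysed acetal exchange with methanol removes all four MOM groups as dimethoxymethane under conditions that the allyl aryl ether and the isolated trisubstituted alkene of the oxepine should tolerate, the C6 and C8 ethers ortho to the ketone being the first to go.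

**Compound list**

1 | isoprene (2-methylbuta-1,3-diene) | C=CC(C)=C | starting material
2 | (2E)-1,4-dibromo-2-methylbut-2-ene | BrC/C(C)=C/CBr | intermediate
3 | cyclohexane-1,3-dione | O=C1CCCC(=O)C1 | starting material
4 | 2-[(2E)-4-bromo-3-methylbut-2-en-1-yl]cyclohexane-1,3-dione (present as its cesium enolate) | O=C1CCCC(=O)C1C/C=C(\C)CBr | intermediate (not isolated)
5 | 1-(prop-1-en-2-yl)spiro[2.5]octane-4,8-dione (racemic, one enantiomer drawn) | CC(=C)[C@@H]1CC12C(=O)CCCC2=O | intermediate
6 | 3-methyl-2,5,8,9-tetrahydro-1-benzoxepin-6(7H)-one | CC1=CCC2=C(CCCC2=O)OC1 | intermediate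
7 | lithium 3-methyl-2,5,8,9-tetrahydro-1-benzoxepin-6-olate (cross-conjugated enolate) | [Li]OC1=CCCC2=C1CC=C(C)CO2 | intermediate (not isolated)
8 | 3-methyl-7-(phenylselanyl)-2,5,8,9-tetrahydro-1-benzoxepin-6(7H)-one (racemic, one enantiomer drawn) | CC1=CCC2=C(CC[C@H]([Se]c3ccccc3)C2=O)OC1 | intermediate
9 | 7-(benzeneseleninyl)-3-methyl-2,5,8,9-tetrahydro-1-benzoxepin-6(7H)-one (racemic, both configurations at selenium) | CC1=CCC2=C(CC[C@H]([Se](=O)c3ccccc3)C2=O)OC1 | intermediate (not isolated)
10 | 3-methyl-2,5-dihydro-1-benzoxepin-6(9H)-one | CC1=CCC2=C(CC=CC2=O)OC1 | intermediate (not isolated)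
11 | 3-methyl-2,5-dihydro-1-benzoxepin-6-ol | CC1=CCc2c(O)cccc2OC1 | intermediate
12 | 6-(methoxymethoxy)-3-methyl-2,5-dihydro-1-benzoxepine | CC1=CCc2c(OCOC)cccc2OC1 | intermediate
13 | 2-[6-(methoxymethoxy)-3-methyl-2,5-dihydro-1-benzoxepin-8-yl]-4,4,5,5-tetramethyl-1,3,2-dioxaborolane | CC1=CCc2c(OCOC)cc(B3OC(C)(C)C(C)(C)O3)cc2OC1 | intermediate (not isolated)
14 | 6-(methoxymethoxy)-3-methyl-2,5-dihydro-1-benzoxepin-8-ol | CC1=CCc2c(OCOC)cc(O)cc2OC1 | intermediate
15 | 6,8-bis(methoxymethoxy)-3-methyl-2,5-dihydro-1-benzoxepine | CC1=CCc2c(OCOC)cc(OCOC)cc2OC1 | intermediate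
16 | 3-(3,4-dihydroxyphenyl)propanoic acid | OC(=O)CCc1ccc(O)c(O)c1 | starting material
17 | 1H-benzotriazol-1-yl 3-(3,4-dihydroxyphenyl)propanoate | O=C(CCc1ccc(O)c(O)c1)On1nnc2ccccc12 | intermediate (not isolated)
18 | 3-(3,4-dihydroxyphenyl)-N-methoxy-N-methylpropanamide | CON(C)C(=O)CCc1ccc(O)c(O)c1 | intermediate
19 | 3-[3,4-bis(methoxymethoxy)phenyl]-N-methoxy-N-methylpropanamide | CON(C)C(=O)CCc1ccc(OCOC)c(OCOC)c1 | intermediate
20 | [6,8-bis(methoxymethoxy)-3-methyl-2,5-dihydro-1-benzoxepin-7-yl]lithium | CC1=CCc2c(OCOC)c([Li])c(OCOC)cc2OC1 | intermediate (not isolated)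
21 | lithium 1-[6,8-bis(methoxymethoxy)-3-methyl-2,5-dihydro-1-benzoxepin-7-yl]-3-[3,4-bis(methoxymethoxy)phenyl]-1-[methoxy(methyl)amino]propan-1-olate (racemic, one enantiomer drawn) | CC1=CCc2c(OCOC)c([C@@](O[Li])(CCc3ccc(OCOC)c(OCOC)c3)N(C)OC)c(OCOC)cc2OC1 | intermediate (not isolated)
22 | 1-[6,8-bis(methoxymethoxy)-3-methyl-2,5-dihydro-1-benzoxepin-7-yl]-3-[3,4-bis(methoxymethoxy)phenyl]propan-1-one | CC1=CCc2c(OCOC)c(C(=O)CCc3ccc(OCOC)c(OCOC)c3)c(OCOC)cc2OC1 | intermediate
23 | 1-(6,8-dihydroxy-3-methyl-2,5-dihydro-1-benzoxepin-7-yl)-3-(3,4-dihydroxyphenyl)propan-1-one | CC1=CCc2c(cc(O)c(C(=O)CCc3ccc(O)c(O)c3)c2O)OC1 | target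

**Step count and risks**

Total step count: 12. Longest linear sequence: 10 steps (steps 1–8, 11 and 12, from isoprene); the side-chain branch adds steps 9 and 10.

Steps most likely to fail:

Step 2. The alkylation may begin at the CH2Br next to the methyl-bearing carbon, or at oxygen. Ring closure would then lead to the 1-methyl-1-vinyl spirocycle (and on to a 4-methyl oxepine) or to dihydrofurans. The fallback fixes the regiochemistry by leaving-group ability; it sets out from isoprene 1 and returns at 5. Chloroacetoxylation of 1 (t-BuOCl, AcOH, then acid-catalysed equilibration to the 1,4-adduct) would give (2E)-4-chloro-3-methylbut-2-en-1-yl acetate F1. Methanolysis (K2CO3, MeOH, 0 °C) would give (2E)-4-chloro-3-methylbut-2-en-1-ol F2, and PBr3 (Et2O, 0 °C) would give (2E)-1-bromo-4-chloro-3-methylbut-2-ene F3. With dione 3 and Cs2CO3 the bromide end must react first, so that 2-[(2E)-4-chloro-3-methylbut-2-en-1-yl]cyclohexane-1,3-dione F4 can only close by SN2' loss of chloride to spirodione 5.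

Step 3. Ionic opening of the cyclopropane and re-closure through oxygen (Cloke–Wilson pathway) may outrun the sigmatropic shift. Prolonged heating may also drain the oxepine back through 5 into the dihydrofuran. The fallback builds the same ring by metathesis; it sets out from dione 3 and returns at 6. Tsuji–Trost C-allylation (allyl acetate, Pd(PPh3)4 as the source of zerovalent palladium, THF) would give 2-(prop-2-en-1-yl)cyclohexane-1,3-dione F5. Mitsunobu O-alkylation with 2-methylprop-2-en-1-ol (PPh3, DIAD, THF) would give 3-[(2-methylprop-2-en-1-yl)oxy]-2-(prop-2-en-1-yl)cyclohex-2-en-1-one F6. Ring-closing metathesis with the second-generation Grubbs catalyst RuCl2(=CHPh)(H2IMes)(PCy3) (CH2Cl2, 40 °C) would then close the seven-membered ring with loss of ethene to give 6.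

Step 11. The doubly ortho-substituted aryllithium may transfer a proton instead of adding, by deprotonating the amide at its α-CH2 or at the N-OCH3 group, so that acyl transfer stalls. The fallback uses a more electrophilic carbonyl and a separate oxidation; it sets out from amide 19 and arene 15 and returns at 22. Reduction of 19 (LiAlH4, THF, −40 °C) would give 3-[3,4-bis(methoxymethoxy)phenyl]propanal F7. Aryllithium 20, made from 15 as before, should add to it at −78 °C to give, after aqueous NH4Cl, racemic 1-[6,8-bis(methoxymethoxy)-3-methyl-2,5-dihydro-1-benzoxepin-7-yl]-3-[3,4-bis(methoxymethoxy)phenyl]propan-1-ol F8. Dess–Martin periodinane (NaHCO3, CH2Cl2, rt) would oxidise F8 to ketone 22.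

**Further compounds**

F1 | step 2 | (2E)-4-chloro-3-methylbut-2-en-1-yl acetate | CC(=O)OC/C=C(\C)CCl
F2 | step 2 | (2E)-4-chloro-3-methylbut-2-en-1-ol | OC/C=C(\C)CCl
F3 | step 2 | (2E)-1-bromo-4-chloro-3-methylbut-2-ene | BrC/C=C(\C)CCl
F4 | step 2 | 2-[(2E)-4-chloro-3-methylbut-2-en-1-yl]cyclohexane-1,3-dione | O=C1CCCC(=O)C1C/C=C(\C)CCl
F5 | step 3 | 2-(prop-2-en-1-yl)cyclohexane-1,3-dione | O=C1CCCC(=O)C1CC=C
F6 | step 3 | 3-[(2-methylprop-2-en-1-yl)oxy]-2-(prop-2-en-1-yl)cyclohex-2-en-1-one | C=CCC1=C(OCC(C)=C)CCCC1=O
F7 | step 11 | 3-[3,4-bis(methoxymethoxy)phenyl]propanal | O=CCCc1ccc(OCOC)c(OCOC)c1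
F8 | step 11 | 1-[6,8-bis(methoxymethoxy)-3-methyl-2,5-dihydro-1-benzoxepin-7-yl]-3-[3,4-bis(methoxymethoxy)phenyl]propan-1-ol (racemic, one enantiomer drawn) | CC1=CCc2c(OCOC)c([C@@H](O)CCc3ccc(OCOC)c(OCOC)c3)c(OCOC)cc2OC1
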